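**Retrosynthetic overview**

- Labels and feature: ring A is the central arene (C1 enoyl, C2 OH, C3 H, C4 OMe, C5 O-aryl, C6 H), ring B the 4-hydroxystyryl arene, ring C the para-phenylene on the ether oxygen, ring D the 2,4-dihydroxybenzoyl arene. C2–C3–C4–C5 of ring A carry O, H, OMe and O-aryl in the order of a 4-aryloxy-3-methoxybut-2-enoate chain, and C1/C6 (acyl, H) map onto a terminal alkynyl ketone.
- Last disconnection: the ring C–CH= bond of the MOM-protected bichalcone 18 (Heck), giving aryl iodide 13 and the ring D aryl vinyl ketone 17.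
- Key disconnection: ring A of 12 is opened at C1–C2 and C5–C6 into diene 5 and enynone 9. The diaryl ether C–O bond is thus made earlier, as an SN2 bond on an sp3 carbon (step 1).
- Ring order: rings B, C and D are bought; ring A is the only ring formed (step 5). Protection of C2–OH, the Heck coupling and global MOM removal follow.

Key step: step 5

Remark: compounds 2 (the methyl enol ether of methyl 4-chloroacetoacetate), 6 and 7 are treated as catalogue chemicals.

**Route**

Step 1
Reactants: 1 4-iodophenol; 2 methyl (E)-4-chloro-3-methoxybut-2-enoate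
Product: 3 methyl (E)-4-(4-iodophenoxy)-3-methoxybut-2-enoate
Conditions: K2CO3, NaI (cat.), acetone, reflux
Reagents that add atoms: none
Why: Williamson ether synthesis in which the phenoxide displaces the primary chloride next to the enol ether (SN2, helped by in situ Finkelstein exchange), while carbonate is too weak to enolize the β-methoxy enoate and the E geometry is untouched.

Step 2
Reactants: 3 methyl (E)-4-(4-iodophenoxy)-3-methoxybut-2-enoate
Product: 5 (1Z,3Z)-4-(4-iodophenoxy)-1,3-dimethoxy-1-(trimethylsilyloxy)buta-1,3-diene, via lithium dienolate 4 (not isolated)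
Conditions: LiN(i-Pr)2 (commercial solution), THF, −78 °C; Me3SiCl, −78 to 0 °C; pentane, filtration under argon, used crude
Reagents that add atoms: chlorotrimethylsilane, C[Si](C)(C)Cl
Why: Kinetic γ-deprotonation of a β-alkoxy enoate followed by O-silylation is the standard preparation of 1,3-dialkoxy-1-silyloxybutadienes (vinylketene acetals); at −78 °C the γ-C–H should be removed much faster than any ring C–H of the iodoarene, and the aryloxy group should sit on the outside of the U-shaped dienolate, the geometry suited to cycloaddition.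

Step 3
Reactants: 6 4-(methoxymethoxy)benzaldehyde; 7 diethyl {2-[methoxy(methyl)amino]-2-oxoethyl}phosphonate
Product: 8 (E)-N-methoxy-3-[4-(methoxymethoxy)phenyl]-N-methylprop-2-enamide
Conditions: NaH, THF, 0 °C to rt
Reagents that add atoms: none
Why: Horner–Wadsworth–Emmons olefination with a stabilized amide phosphonate, which should give the E-alkene under thermodynamic control and leaves the MOM ether alone.

Step 4
Reactants: 8 (E)-N-methoxy-3-[4-(methoxymethoxy)phenyl]-N-methylprop-2-enamide
Product: 9 (E)-1-[4-(methoxymethoxy)phenyl]pent-1-en-4-yn-3-one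
Conditions: HC≡CMgBr (0.5 M in THF), THF, 0 °C; inverse quench into cold 1 M HCl
Reagents that add atoms: ethynylmagnesium bromide, C#C[Mg]Br
Why: Weinreb ketone synthesis, in which magnesium chelation by the N-methoxy group limits the reaction to a single 1,2-addition, and the cold acidic inverse quench protonates the released amine before it can add to the ynone.

Step 5
Reactants: 5 (1Z,3Z)-4-(4-iodophenoxy)-1,3-dimethoxy-1-(trimethylsilyloxy)buta-1,3-diene; 9 (E)-1-[4-(methoxymethoxy)phenyl]pent-1-en-4-yn-3-one
Product: 12 (E)-1-[2-hydroxy-5-(4-iodophenoxy)-4-methoxyphenyl]-3-[4-(methoxymethoxy)phenyl]prop-2-en-1-one, via cyclohexadiene cycloadduct 10 (not isolated), via aryl trimethylsilyl ether 11 (not isolated)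
Conditions: 5 (1.5–2 equiv), PhMe, 0 °C to rt, then 60 °C; then 0.5 M HCl, THF, 0 °C, short
Reagents that add atoms: none
Why: Diene 5 and the terminal triple bond of 9 should combine in a polarized, asynchronous Diels–Alder reaction in which the aryloxy-bearing diene terminus (its most nucleophilic carbon) bonds to the alkyne CH and the ketene acetal carbon to the acyl-bearing alkyne carbon, so that ring A closes intermolecularly by [4+2] cycloaddition through the new C5–C6 and C1–C2 bonds. The closest known reaction is the benzannulation of 1,3-dialkoxy-1-silyloxybutadienes with acetylenic ketones and esters, which gives 2-hydroxy-4-methoxyaryl carbonyl compounds; the aryloxy group on the diene terminus is the only new element. Cycloadduct 10 is a cyclohexa-1,4-diene whose ketal carbon carries no hydrogen, so it can aromatize only by 1,4-loss of methanol with the C5 hydrogen, which keeps the diaryl ether and gives silyl ether 11, and dilute acid then frees the hydrogen-bonded phenol. The regiochemistry needed (hydroxyl ortho to the ketone, aryloxy meta to it) follows from pairing the nucleophilic diene terminus with the electrophilic β-carbon of the ynone, and the site selectivity needed (alkyne, not the styryl alkene) from the unhindered, more electrophilic terminal triple bond against a β-aryl enone deactivated by its para-oxygen donor. No stereocenter survives: the two transient stereocenters of 10 and the ketene acetal geometry are erased on aromatization, and the E-alkene of 9 is not touched.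

Step 6
Reactants: 12 (E)-1-[2-hydroxy-5-(4-iodophenoxy)-4-methoxyphenyl]-3-[4-(methoxymethoxy)phenyl]prop-2-en-1-one
Product: 13 (E)-1-[5-(4-iodophenoxy)-4-methoxy-2-(methoxymethoxy)phenyl]-3-[4-(methoxymethoxy)phenyl]prop-2-en-1-one
Conditions: NaH, MOMCl, DMF, 0 °C
Reagents that add atoms: chloromethyl methyl ether, COCCl
Why: Williamson-type O-alkylation of the sodium phenoxide; full deprotonation is needed for the hydrogen-bonded ortho-hydroxy ketone, and in aprotic DMF closure of the phenoxide onto the enone is uphill because it would trade a phenoxide for a ketone enolate.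

Step 7
Reactants: 14 2,4-dihydroxybenzaldehyde
Product: 15 2,4-bis(methoxymethoxy)benzaldehyde
Conditions: NaH, MOMCl, DMF, 0 °C to rt
Reagents that add atoms: chloromethyl methyl ether, COCCl
Why: Double Williamson-type O-alkylation, with NaH chosen so that the hydrogen-bonded 2-hydroxyl reacts as well as the 4-hydroxyl.

Step 8
Reactants: 15 2,4-bis(methoxymethoxy)benzaldehyde
Product: 16 1-[2,4-bis(methoxymethoxy)phenyl]prop-2-en-1-ol (racemic)
Conditions: CH2=CHMgBr, THF, −78 to 0 °C; sat. aq. NH4Cl
Reagents that add atoms: vinylmagnesium bromide, C=C[Mg]Br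
Why: Grignard 1,2-addition to the aldehyde, giving the racemic aryl vinyl carbinol whose single stereocenter is erased in the next step.

Step 9
Reactants: 16 1-[2,4-bis(methoxymethoxy)phenyl]prop-2-en-1-ol
Product: 17 1-[2,4-bis(methoxymethoxy)phenyl]prop-2-en-1-one
Conditions: MnO2 (activated, excess), CH2Cl2, rt; used promptly
Reagents that add atoms: none
Why: MnO2 oxidation of an alcohol that is both benzylic and allylic, mild enough to leave the acetals and the polymerizable vinyl ketone intact.

Step 10
Reactants: 13 (E)-1-[5-(4-iodophenoxy)-4-methoxy-2-(methoxymethoxy)phenyl]-3-[4-(methoxymethoxy)phenyl]prop-2-en-1-one; 17 1-[2,4-bis(methoxymethoxy)phenyl]prop-2-en-1-one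
Product: 18 (E)-1-[2,4-bis(methoxymethoxy)phenyl]-3-{4-[2-methoxy-4-(methoxymethoxy)-5-{(E)-3-[4-(methoxymethoxy)phenyl]prop-2-enoyl}phenoxy]phenyl}prop-2-en-1-one
Conditions: 17 (1.5 equiv), Pd(OAc)2 (5 mol %), Bu4NCl, NaHCO3, DMF, 60 °C
Reagents that add atoms: none
Why: Mizoroki–Heck reaction under ligand-free phase-transfer conditions, in which oxidative addition of the aryl iodide to zerovalent palladium, insertion of the terminal vinyl ketone with aryl at the CH2 carbon and syn β-hydride elimination give the E-enone, the 1,2-disubstituted enone already present inserts far more slowly, and hydrogencarbonate instead of an amine base avoids the reductive Heck pathway.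

Step 11
Reactants: 18 the fully MOM-protected bichalcone
Product: 19 (E)-1-(2,4-dihydroxyphenyl)-3-{4-[4-hydroxy-5-[(E)-3-(4-hydroxyphenyl)prop-2-enoyl]-2-methoxyphenoxy]phenyl}prop-2-en-1-one (target)
Conditions: HCl (1.25 M in MeOH), THF, 45 °C; stopped at full conversion
Reagents that add atoms: none
Why: Acid-catalysed acetal exchange with methanol should remove all four MOM groups as dimethoxymethane, while the aryl methyl ether, the diaryl ether and both E-enones are stable to dilute methanolic HCl at this temperature.

**Compound list**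

1 | 4-iodophenol | Oc1ccc(I)cc1 | starting material
2 | methyl (E)-4-chloro-3-methoxybut-2-enoate | COC(=O)/C=C(/OC)CCl | starting material
3 | methyl (E)-4-(4-iodophenoxy)-3-methoxybut-2-enoate | COC(=O)/C=C(/OC)COc1ccc(I)cc1 | intermediate
4 | lithium (1E,3Z)-4-(4-iodophenoxy)-1,3-dimethoxybuta-1,3-dien-1-olate | [Li+].CO/C([O-])=C/C(OC)=C/Oc1ccc(I)cc1 | intermediate
5 | (1Z,3Z)-4-(4-iodophenoxy)-1,3-dimethoxy-1-(trimethylsilyloxy)buta-1,3-diene | CO/C(O[Si](C)(C)C)=C/C(OC)=C/Oc1ccc(I)cc1 | intermediate
6 | 4-(methoxymethoxy)benzaldehyde | COCOc1ccc(C=O)cc1 | starting material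
7 | diethyl {2-[methoxy(methyl)amino]-2-oxoethyl}phosphonate | CCOP(=O)(OCC)CC(=O)N(C)OC | starting material
8 | (E)-N-methoxy-3-[4-(methoxymethoxy)phenyl]-N-methylprop-2-enamide | CON(C)C(=O)/C=C/c1ccc(OCOC)cc1 | intermediate
9 | (E)-1-[4-(methoxymethoxy)phenyl]pent-1-en-4-yn-3-one | C#CC(=O)/C=C/c1ccc(OCOC)cc1 | intermediate
10 | (E)-1-[3-(4-iodophenoxy)-4,6-dimethoxy-6-(trimethylsilyloxy)cyclohexa-1,4-dien-1-yl]-3-[4-(methoxymethoxy)phenyl]prop-2-en-1-one (mixture of diastereomers) | COCOc1ccc(/C=C/C(=O)C2=CC(Oc3ccc(I)cc3)C(OC)=CC2(OC)O[Si](C)(C)C)cc1 | intermediate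
11 | (E)-1-[5-(4-iodophenoxy)-4-methoxy-2-(trimethylsilyloxy)phenyl]-3-[4-(methoxymethoxy)phenyl]prop-2-en-1-one | COCOc1ccc(/C=C/C(=O)c2cc(Oc3ccc(I)cc3)c(OC)cc2O[Si](C)(C)C)cc1 | intermediate
12 | (E)-1-[2-hydroxy-5-(4-iodophenoxy)-4-methoxyphenyl]-3-[4-(methoxymethoxy)phenyl]prop-2-en-1-one | COCOc1ccc(/C=C/C(=O)c2cc(Oc3ccc(I)cc3)c(OC)cc2O)cc1 | intermediate
13 | (E)-1-[5-(4-iodophenoxy)-4-methoxy-2-(methoxymethoxy)phenyl]-3-[4-(methoxymethoxy)phenyl]prop-2-en-1-one | COCOc1ccc(/C=C/C(=O)c2cc(Oc3ccc(I)cc3)c(OC)cc2OCOC)cc1 | intermediate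
14 | 2,4-dihydroxybenzaldehyde | O=Cc1ccc(O)cc1O | starting material
15 | 2,4-bis(methoxymethoxy)benzaldehyde | COCOc1ccc(C=O)c(OCOC)c1 | intermediate
16 | 1-[2,4-bis(methoxymethoxy)phenyl]prop-2-en-1-ol (racemic) | C=CC(O)c1ccc(OCOC)cc1OCOC | intermediate
17 | 1-[2,4-bis(methoxymethoxy)phenyl]prop-2-en-1-one | C=CC(=O)c1ccc(OCOC)cc1OCOC | intermediate
18 | (E)-1-[2,4-bis(methoxymethoxy)phenyl]-3-{4-[2-methoxy-4-(methoxymethoxy)-5-{(E)-3-[4-(methoxymethoxy)phenyl]prop-2-enoyl}phenoxy]phenyl}prop-2-en-1-one | COCOc1ccc(/C=C/C(=O)c2cc(Oc3ccc(/C=C/C(=O)c4ccc(OCOC)cc4OCOC)cc3)c(OC)cc2OCOC)cc1 | intermediate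
19 | (E)-1-(2,4-dihydroxyphenyl)-3-{4-[4-hydroxy-5-[(E)-3-(4-hydroxyphenyl)prop-2-enoyl]-2-methoxyphenoxy]phenyl}prop-2-en-1-one | COc1cc(O)c(C(=O)/C=C/c2ccc(O)cc2)cc1Oc1ccc(/C=C/C(=O)c2ccc(O)cc2O)cc1 | target

**Step count**

Total step count: 11.
Longest linear sequence: 6 steps (steps 1, 2, 5, 6, 10, 11; the branch through steps 3 and 4 is equally long).

**Steps most likely to fail**

1. Step 5, together with the crude diene from step 2 that it consumes. The first C–C bond may form without ring closure, so that an open-chain conjugate adduct or enynone oligomers accumulate. A diene formed as a mixture of geometries, or partly hydrolysed on handling, may react only in part. Aromatization may also run with loss of silanol instead of methanol and leave a methyl ether at C2. The fallback uses no cycloaddition: ring A is taken with its oxygens in place and the diaryl ether is made by copper catalysis. It sets out from aldehyde 6 (with purchased methoxyhydroquinone and 1,4-diiodobenzene) and comes back to the route at 13. Methoxyhydroquinone is C-acetylated para to its methoxy group (AcOH, BF3·OEt2, 90 °C) to give 1-(2,5-dihydroxy-4-methoxyphenyl)ethanone F1. Ullmann ether coupling of the free 5-hydroxyl of F1 with excess 1,4-diiodobenzene (CuI, N,N-dimethylglycine, Cs2CO3, dioxane, 90 °C, argon) should give 1-[2-hydroxy-5-(4-iodophenoxy)-4-methoxyphenyl]ethanone F2, since the hydrogen-bonded, acyl-flanked 2-hydroxyl is the poorer nucleophile and the excess of diiodide holds the reaction at mono-coupling. NaH and MOMCl in DMF give 1-[5-(4-iodophenoxy)-4-methoxy-2-(methoxymethoxy)phenyl]ethanone F3. Claisen–Schmidt condensation of F3 with 6 (KOH, EtOH, rt) gives 13.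

2. Step 10. Vinyl ketone 17 may polymerize under base and heat faster than it inserts, or a palladium hydride may reduce the enone and give the saturated ketone. The fallback forms the same C=C bond by olefin cross-metathesis under neutral conditions; it sets out from 13 and comes back at 18. Suzuki–Miyaura vinylation of 13 with potassium vinyltrifluoroborate (PdCl2(dppf), Cs2CO3, THF–H2O, 80 °C) gives (E)-1-[5-(4-ethenylphenoxy)-4-methoxy-2-(methoxymethoxy)phenyl]-3-[4-(methoxymethoxy)phenyl]prop-2-en-1-one F4. Cross-metathesis of F4 with 17 (second-generation Hoveyda–Grubbs catalyst, CH2Cl2, 40 °C, loss of ethene) should give 18 with E selectivity, the internal chalcone alkene being a poor metathesis substrate.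

3. Step 4. The N,O-dimethylhydroxylamine set free at the quench may add in conjugate fashion to the terminal ynone, or the cross-conjugated enynone may decompose under the basic reaction mixture. The fallback is a redox route in which the ynone never meets an amine; it sets out from 8 and comes back at 9. Reduction of 8 with i-Bu2AlH (THF, −78 °C) gives (E)-3-[4-(methoxymethoxy)phenyl]prop-2-enal F5. Addition of HC≡CMgBr (THF, 0 °C) gives racemic (E)-1-[4-(methoxymethoxy)phenyl]pent-1-en-4-yn-3-ol F6. MnO2 (CH2Cl2, rt) oxidizes this doubly activated alcohol to 9.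

**Further compounds**

F1 | step 5 | 1-(2,5-dihydroxy-4-methoxyphenyl)ethanone | CC(=O)c1cc(O)c(OC)cc1O
F2 | step 5 | 1-[2-hydroxy-5-(4-iodophenoxy)-4-methoxyphenyl]ethanone | CC(=O)c1cc(Oc2ccc(I)cc2)c(OC)cc1O
F3 | step 5 | 1-[5-(4-iodophenoxy)-4-methoxy-2-(methoxymethoxy)phenyl]ethanone | CC(=O)c1cc(Oc2ccc(I)cc2)c(OC)cc1OCOC
F4 | step 10 | (E)-1-[5-(4-ethenylphenoxy)-4-methoxy-2-(methoxymethoxy)phenyl]-3-[4-(methoxymethoxy)phenyl]prop-2-en-1-one | COCOc1ccc(/C=C/C(=O)c2cc(Oc3ccc(C=C)cc3)c(OC)cc2OCOC)cc1
F5 | step 4 | (E)-3-[4-(methoxymethoxy)phenyl]prop-2-enal | O=C/C=C/c1ccc(OCOC)cc1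
F6 | step 4 | (E)-1-[4-(methoxymethoxy)phenyl]pent-1-en-4-yn-3-ol | C#CC(O)/C=C/c1ccc(OCOC)cc1
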